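## Retrosynthetic overview

1. The target ← removal of one acetate and three silyl groups from a protected 3′-alkylated chalcone. Its C3′–C7 bond and the (7R) diaryl methine come from an aromatic Claisen [3,3] shift of a 2′-O-allyl aryl ether (1,3-chirality transfer, E-alkene).
2. That ether ← late Mitsunobu union of two halves of similar size: 4′-O-silyl cardamonin (chalcone half) and a (3R,5S,6E)-1,7-diarylhept-6-ene-3,5-diol derivative (heptanoid half).
3. Chalcone half ← resorcinol: C–H borylation/oxidation (third oxygen), ortho-formylation, methyl ketone, Claisen–Schmidt condensation with benzaldehyde.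
4. Heptanoid half ← 4-iodophenol (twice), allyl alcohol, ethyl diazoacetate and a vinyl Grignard: Heck, Roskamp, Noyori hydrogenation (C3), Heck, CBS reduction (C5).
5. Rings: none is built. Ring A comes from resorcinol, ring B from benzaldehyde, and the two hydroxyphenyl rings (C and D) from 4-iodophenol.

Assumption and conventions: the SMILES is read as (3R,7R) with both C=C bonds E, in heptanoid locants (C1 = CH2 on ring D, C3 = carbinol, C7 = diaryl methine); primed locants are ring A; MOM = CH3OCH2, TBS = tert-butyldimethylsilyl.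

## Route

**Chalcone half (fragment A)**

Step 1
Reactants: 1 resorcinol
Product: 2 1,3-bis(methoxymethoxy)benzene
Conditions: NaH, MOMCl, DMF, 0 °C → rt
Reagents that add atoms: chloromethyl methyl ether (MOMCl), COCCl
Why: Williamson-type O-alkylation of both phenoxides gives base-stable acetal ethers and leaves C5 as the only ring C–H without an ortho substituent.

Step 2
Reactants: 2 1,3-bis(methoxymethoxy)benzene
Product: 4 3,5-bis(methoxymethoxy)phenol, via aryl pinacol boronate 3 (not isolated)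
Conditions: [Ir(OMe)(cod)]2 (1.5 mol%), 4,4'-di-tert-butyl-2,2'-bipyridine (3 mol%), B2pin2 (0.6 equiv), THF, 80 °C; then aq. NaOH, H2O2, 0 °C → rt
Reagents that add atoms: bis(pinacolato)diboron, CC1(C)OB(OC1(C)C)B1OC(C)(C)C(C)(C)O1 (boron of 3); hydrogen peroxide, OO (oxygen of 4)
Why: Sterically governed Ir-catalysed C–H borylation (Hartwig–Miyaura type) occurs only at C5, meta to both ethers, and oxidation of the C–B bond installs the third oxygen of ring A.

Step 3
Reactants: 4 3,5-bis(methoxymethoxy)phenol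
Product: 6 2-hydroxy-4,6-bis(methoxymethoxy)benzaldehyde, via salicyl alcohol 5 (not isolated)
Conditions: MgCl2, Et3N, (CH2O)n, MeCN, reflux
Reagents that add atoms: formaldehyde (as paraformaldehyde), C=O
Why: In this Mg-mediated ortho-formylation (Casnati–Skattebøl reaction) the magnesium phenoxide delivers formaldehyde only ortho to the free OH (both ortho sites are equivalent), and a second formaldehyde oxidises the hydroxymethyl intermediate by hydride transfer.

Step 4
Reactants: 6 2-hydroxy-4,6-bis(methoxymethoxy)benzaldehyde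
Product: 7 2-methoxy-4,6-bis(methoxymethoxy)benzaldehyde
Conditions: MeI, K2CO3, DMF, rt
Reagents that add atoms: iodomethane, CI
Why: Williamson O-methylation of the only free (chelated) phenol fixes the future 6′-OMe group.

Step 5
Reactants: 7 2-methoxy-4,6-bis(methoxymethoxy)benzaldehyde
Product: 8 rac-1-[2-methoxy-4,6-bis(methoxymethoxy)phenyl]ethan-1-ol
Conditions: MeMgBr, THF, 0 °C; then aq. NH4Cl
Reagents that add atoms: methylmagnesium bromide, C[Mg]Br
Why: Grignard 1,2-addition to the aldehyde; the carbinol center is formed racemic and is removed in step 6.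

Step 6
Reactants: 8 rac-1-[2-methoxy-4,6-bis(methoxymethoxy)phenyl]ethan-1-ol
Product: 9 1-[2-methoxy-4,6-bis(methoxymethoxy)phenyl]ethan-1-one
Conditions: Dess–Martin periodinane, CH2Cl2, rt
Reagents that add atoms: none
Why: Dess–Martin oxidation of the benzylic alcohol gives the methyl ketone under conditions that leave the MOM acetals intact.

Step 7
Reactants: 9 1-[2-methoxy-4,6-bis(methoxymethoxy)phenyl]ethan-1-one; 10 benzaldehyde
Product: 12 (E)-1-[2-methoxy-4,6-bis(methoxymethoxy)phenyl]-3-phenylprop-2-en-1-one, via aldol adduct 11 (not isolated)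
Conditions: KOH, EtOH/H2O, rt
Reagents that add atoms: none
Why: Claisen–Schmidt (crossed aldol) condensation with a non-enolisable aldehyde, followed by E1cB dehydration to the conjugated E-enone; MOM ethers are stable to hydroxide.

Step 8
Reactants: 12 (E)-1-[2-methoxy-4,6-bis(methoxymethoxy)phenyl]-3-phenylprop-2-en-1-one
Product: 13 cardamonin [(E)-1-(2,4-dihydroxy-6-methoxyphenyl)-3-phenylprop-2-en-1-one]
Conditions: 3 M HCl, MeOH, 50 °C
Reagents that add atoms: none
Why: Acid-catalysed acetal methanolysis removes both MOM groups, and the hydrogen-bonded 2′-hydroxychalcone survives the short exposure.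

Step 9
Reactants: 13 cardamonin
Product: 14 (E)-1-[4-(TBSO)-2-hydroxy-6-methoxyphenyl]-3-phenylprop-2-en-1-one (4′-O-TBS-cardamonin)
Conditions: TBSCl (1.05 equiv), imidazole, CH2Cl2, 0 °C
Reagents that add atoms: tert-butyldimethylsilyl chloride, CC(C)(C)[Si](C)(C)Cl
Why: Selective silylation of the more acidic, non-chelated 4′-OH; the 2′-OH hydrogen-bonded to the carbonyl stays free for the coupling.

**Heptanoid half (fragment B)**

Step 10
Reactants: 15 4-iodophenol
Product: 16 tert-butyl(4-iodophenoxy)dimethylsilane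
Conditions: TBSCl, imidazole, DMF, rt
Reagents that add atoms: tert-butyldimethylsilyl chloride, CC(C)(C)[Si](C)(C)Cl
Why: Standard silylation masks the phenol of ring D for the organometallic steps.

Step 11
Reactants: 16 tert-butyl(4-iodophenoxy)dimethylsilane; 17 prop-2-en-1-ol (allyl alcohol)
Product: 18 3-[4-(TBSO)phenyl]propanal
Conditions: Pd(OAc)2 (3 mol%), Bu4NCl, NaHCO3, DMF, 45 °C
Reagents that add atoms: none
Why: Mizoroki–Heck arylation under Jeffery conditions; β-hydride elimination toward the carbinol carbon gives the enol and hence the saturated aldehyde.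

Step 12
Reactants: 18 3-[4-(TBSO)phenyl]propanal; 19 ethyl diazoacetate
Product: 20 ethyl 3-oxo-5-[4-(TBSO)phenyl]pentanoate
Conditions: SnCl2 (10 mol%), CH2Cl2, rt
Reagents that add atoms: none
Why: Roskamp homologation: Lewis-acid-promoted addition of the diazo ester to the aldehyde, 1,2-hydride shift and loss of N2 give the β-keto ester.

Step 13
Reactants: 20 ethyl 3-oxo-5-[4-(TBSO)phenyl]pentanoate
Product: 21 ethyl (3R)-3-hydroxy-5-[4-(TBSO)phenyl]pentanoate
Conditions: H2 (50 bar), [RuCl(p-cymene)((R)-BINAP)]Cl (0.5 mol%), EtOH, 50 °C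
Reagents that add atoms: none
Why: Noyori asymmetric hydrogenation of the chelated β-keto ester; the (R)-BINAP–Ru catalyst gives the (R)-alcohol, which becomes the carbinol center C3 of the target.

Step 14
Reactants: 21 ethyl (3R)-3-hydroxy-5-[4-(TBSO)phenyl]pentanoate
Product: 22 ethyl (3R)-3-(TBSO)-5-[4-(TBSO)phenyl]pentanoate
Conditions: TBSCl, imidazole, DMF, rt
Reagents that add atoms: tert-butyldimethylsilyl chloride, CC(C)(C)[Si](C)(C)Cl
Why: Silylation protects the C3 hydroxyl so that it cannot cyclise onto the allylic position later.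

Step 15
Reactants: 22 ethyl (3R)-3-(TBSO)-5-[4-(TBSO)phenyl]pentanoate
Product: 23 (3R)-N-methoxy-N-methyl-3-(TBSO)-5-[4-(TBSO)phenyl]pentanamide
Conditions: MeNH(OMe)·HCl, iPrMgCl, THF, −20 → 0 °C
Reagents that add atoms: N,O-dimethylhydroxylamine hydrochloride, CNOC.Cl
Why: Aminolysis of the ester by the magnesium amide gives the Weinreb amide without touching the β-silyloxy center.

Step 16
Reactants: 23 (3R)-N-methoxy-N-methyl-3-(TBSO)-5-[4-(TBSO)phenyl]pentanamide
Product: 24 (5R)-5-(TBSO)-7-[4-(TBSO)phenyl]hept-1-en-3-one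
Conditions: CH2=CHMgBr, THF, 0 °C; then inverse quench into cold aq. NH4Cl
Reagents that add atoms: vinylmagnesium bromide, C=C[Mg]Br
Why: Weinreb ketone synthesis: the chelated tetrahedral intermediate stops the addition at the vinyl ketone.

Step 17
Reactants: 15 4-iodophenol
Product: 25 4-iodophenyl acetate
Conditions: Ac2O, pyridine, CH2Cl2, rt
Reagents that add atoms: acetic anhydride, CC(=O)OC(C)=O
Why: O-acylation; the acetate keeps ring C electron-poor, which disfavours ionisation of the cinnamyl system in steps 20 and 21.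

Step 18
Reactants: 24 (5R)-5-(TBSO)-7-[4-(TBSO)phenyl]hept-1-en-3-one; 25 4-iodophenyl acetate
Product: 26 4-[(1E,5R)-3-oxo-5-(TBSO)-7-[4-(TBSO)phenyl]hept-1-en-1-yl]phenyl acetate
Conditions: Pd(OAc)2 (5 mol%), Bu4NCl, NaHCO3, DMF, 50 °C
Reagents that add atoms: none
Why: Mizoroki–Heck arylation of the terminal enone carbon; syn insertion and syn β-hydride elimination give the E-enone, and the weak base does not eliminate the β-silyloxy group.

Step 19
Reactants: 26 4-[(1E,5R)-3-oxo-5-(TBSO)-7-[4-(TBSO)phenyl]hept-1-en-1-yl]phenyl acetate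
Product: 27 4-[(1E,3S,5R)-3-hydroxy-5-(TBSO)-7-[4-(TBSO)phenyl]hept-1-en-1-yl]phenyl acetate
Conditions: (R)-2-methyl-CBS-oxazaborolidine (0.2 equiv), BH3·SMe2, THF, −30 °C; then MeOH
Reagents that add atoms: none
Why: Corey–Bakshi–Shibata reduction under catalyst control: with the styryl group as the large substituent the (R)-oxazaborolidine gives the (S)-allylic alcohol (1,2-reduction), and the minor diastereomer is separable.

**Union and endgame**

Step 20
Reactants: 14 4′-O-TBS-cardamonin; 27 4-[(1E,3S,5R)-3-hydroxy-5-(TBSO)-7-[4-(TBSO)phenyl]hept-1-en-1-yl]phenyl acetate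
Product: 28 (E)-1-{2-{[(1E,3R,5R)-1-(4-acetoxyphenyl)-5-(TBSO)-7-[4-(TBSO)phenyl]hept-1-en-3-yl]oxy}-4-(TBSO)-6-methoxyphenyl}-3-phenylprop-2-en-1-one
Conditions: PPh3, DIAD, toluene, 0 °C → rt
Reagents that add atoms: none
Why: Mitsunobu etherification: the only free OH of 14 (2′-OH) displaces the activated allylic alcohol by SN2 with inversion, turning the (S)-carbinol into the (R)-aryl ether; the non-polar solvent and the electron-poor acetoxyphenyl ring suppress SN1 and SN2′ pathways.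

Step 21
Reactants: 28 aryl allyl ether
Product: 30 (E)-1-{3-[(1R,2E,5R)-1-(4-acetoxyphenyl)-5-(TBSO)-7-[4-(TBSO)phenyl]hept-2-en-1-yl]-4-(TBSO)-2-hydroxy-6-methoxyphenyl}-3-phenylprop-2-en-1-one, via ortho-dienone 29 (not isolated)
Conditions: degassed mesitylene, BHT (cat.), 160 °C, sealed tube
Reagents that add atoms: none
Why: Aromatic Claisen rearrangement ([3,3]-sigmatropic shift): the acyl group blocks C1′, so C7 bonds to C3′ through a chair transition state with the chain equatorial, which gives the E-alkene and transfers the (R) C–O center suprafacially into the (R) diaryl methine before the dienone tautomerises to the chelated phenol.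

Step 22
Reactants: 30 Claisen product
Product: 31 (E)-1-{3-[(1R,2E,5R)-5-(TBSO)-1,7-bis(4-hydroxyphenyl)hept-2-en-1-yl]-2,4-dihydroxy-6-methoxyphenyl}-3-phenylprop-2-en-1-one
Conditions: K2CO3, MeOH, 0 °C → rt, under argon
Reagents that add atoms: none
Why: Base-catalysed methanolysis cleaves the aryl acetate and both aryl silyl ethers (phenoxide leaving groups) while the secondary alkyl silyl ether and both stereocenters are untouched.

Step 23
Reactants: 31 3-O-TBS derivative of the target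
Product: 32 (E)-1-{2,4-dihydroxy-3-[(1R,2E,5R)-5-hydroxy-1,7-bis(4-hydroxyphenyl)hept-2-en-1-yl]-6-methoxyphenyl}-3-phenylprop-2-en-1-one
Conditions: HF·pyridine, pyridine/THF, 0 °C → rt
Reagents that add atoms: none
Why: Fluoride-driven desilylation under buffered, weakly acidic conditions frees the C3 hydroxyl without epimerisation, alkene migration or flavanone formation.

## Compound list

1 | resorcinol (benzene-1,3-diol) | Oc1cccc(O)c1 | starting material
2 | 1,3-bis(methoxymethoxy)benzene | COCOc1cccc(OCOC)c1 | intermediate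
3 | 2-[3,5-bis(methoxymethoxy)phenyl]-4,4,5,5-tetramethyl-1,3,2-dioxaborolane | COCOc1cc(OCOC)cc(B2OC(C)(C)C(C)(C)O2)c1 | intermediate (not isolated)
4 | 3,5-bis(methoxymethoxy)phenol | COCOc1cc(O)cc(OCOC)c1 | intermediate
5 | 2-(hydroxymethyl)-3,5-bis(methoxymethoxy)phenol | COCOc1cc(O)c(CO)c(OCOC)c1 | intermediate (not isolated)
6 | 2-hydroxy-4,6-bis(methoxymethoxy)benzaldehyde | COCOc1cc(O)c(C=O)c(OCOC)c1 | intermediate
7 | 2-methoxy-4,6-bis(methoxymethoxy)benzaldehyde | COCOc1cc(OC)c(C=O)c(OCOC)c1 | intermediate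
8 | rac-1-[2-methoxy-4,6-bis(methoxymethoxy)phenyl]ethan-1-ol | COCOc1cc(OC)c(C(C)O)c(OCOC)c1 | intermediate
9 | 1-[2-methoxy-4,6-bis(methoxymethoxy)phenyl]ethan-1-one | COCOc1cc(OC)c(C(C)=O)c(OCOC)c1 | intermediate
10 | benzaldehyde | O=Cc1ccccc1 | starting material
11 | rac-3-hydroxy-1-[2-methoxy-4,6-bis(methoxymethoxy)phenyl]-3-phenylpropan-1-one | COCOc1cc(OC)c(C(=O)CC(O)c2ccccc2)c(OCOC)c1 | intermediate (not isolated)
12 | (E)-1-[2-methoxy-4,6-bis(methoxymethoxy)phenyl]-3-phenylprop-2-en-1-one | COCOc1cc(OC)c(C(=O)/C=C/c2ccccc2)c(OCOC)c1 | intermediate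
13 | cardamonin, (E)-1-(2,4-dihydroxy-6-methoxyphenyl)-3-phenylprop-2-en-1-one | COc1cc(O)cc(O)c1C(=O)/C=C/c1ccccc1 | intermediate
14 | (E)-1-[4-(TBSO)-2-hydroxy-6-methoxyphenyl]-3-phenylprop-2-en-1-one | COc1cc(O[Si](C)(C)C(C)(C)C)cc(O)c1C(=O)/C=C/c1ccccc1 | intermediate
15 | 4-iodophenol | Oc1ccc(I)cc1 | starting material
16 | tert-butyl(4-iodophenoxy)dimethylsilane | CC(C)(C)[Si](C)(C)Oc1ccc(I)cc1 | intermediate
17 | prop-2-en-1-ol (allyl alcohol) | C=CCO | starting material
18 | 3-[4-(TBSO)phenyl]propanal | CC(C)(C)[Si](C)(C)Oc1ccc(CCC=O)cc1 | intermediate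
19 | ethyl diazoacetate | CCOC(=O)C=[N+]=[N-] | starting material
20 | ethyl 3-oxo-5-[4-(TBSO)phenyl]pentanoate | CCOC(=O)CC(=O)CCc1ccc(O[Si](C)(C)C(C)(C)C)cc1 | intermediate
21 | ethyl (3R)-3-hydroxy-5-[4-(TBSO)phenyl]pentanoate | CCOC(=O)C[C@H](O)CCc1ccc(O[Si](C)(C)C(C)(C)C)cc1 | intermediate
22 | ethyl (3R)-3-(TBSO)-5-[4-(TBSO)phenyl]pentanoate | CCOC(=O)C[C@H](O[Si](C)(C)C(C)(C)C)CCc1ccc(O[Si](C)(C)C(C)(C)C)cc1 | intermediate
23 | (3R)-N-methoxy-N-methyl-3-(TBSO)-5-[4-(TBSO)phenyl]pentanamide | CON(C)C(=O)C[C@H](O[Si](C)(C)C(C)(C)C)CCc1ccc(O[Si](C)(C)C(C)(C)C)cc1 | intermediate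
24 | (5R)-5-(TBSO)-7-[4-(TBSO)phenyl]hept-1-en-3-one | C=CC(=O)C[C@H](O[Si](C)(C)C(C)(C)C)CCc1ccc(O[Si](C)(C)C(C)(C)C)cc1 | intermediate
25 | 4-iodophenyl acetate | CC(=O)Oc1ccc(I)cc1 | intermediate
26 | 4-[(1E,5R)-3-oxo-5-(TBSO)-7-[4-(TBSO)phenyl]hept-1-en-1-yl]phenyl acetate | CC(=O)Oc1ccc(/C=C/C(=O)C[C@H](O[Si](C)(C)C(C)(C)C)CCc2ccc(O[Si](C)(C)C(C)(C)C)cc2)cc1 | intermediate
27 | 4-[(1E,3S,5R)-3-hydroxy-5-(TBSO)-7-[4-(TBSO)phenyl]hept-1-en-1-yl]phenyl acetate | CC(=O)Oc1ccc(/C=C/[C@@H](O)C[C@H](O[Si](C)(C)C(C)(C)C)CCc2ccc(O[Si](C)(C)C(C)(C)C)cc2)cc1 | intermediate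
28 | (E)-1-{2-{[(1E,3R,5R)-1-(4-acetoxyphenyl)-5-(TBSO)-7-[4-(TBSO)phenyl]hept-1-en-3-yl]oxy}-4-(TBSO)-6-methoxyphenyl}-3-phenylprop-2-en-1-one | COc1cc(O[Si](C)(C)C(C)(C)C)cc(O[C@@H](/C=C/c2ccc(OC(C)=O)cc2)C[C@H](O[Si](C)(C)C(C)(C)C)CCc2ccc(O[Si](C)(C)C(C)(C)C)cc2)c1C(=O)/C=C/c1ccccc1 | intermediate
29 | (6S)-6-[(1S,2E,5R)-1-(4-acetoxyphenyl)-5-(TBSO)-7-[4-(TBSO)phenyl]hept-2-en-1-yl]-5-(TBSO)-3-methoxy-2-[(E)-3-phenylprop-2-enoyl]cyclohexa-2,4-dien-1-one | COC1=C(C(=O)/C=C/c2ccccc2)C(=O)[C@@H]([C@H](/C=C/C[C@H](O[Si](C)(C)C(C)(C)C)CCc2ccc(O[Si](C)(C)C(C)(C)C)cc2)c2ccc(OC(C)=O)cc2)C(O[Si](C)(C)C(C)(C)C)=C1 | intermediate (not isolated)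
30 | (E)-1-{3-[(1R,2E,5R)-1-(4-acetoxyphenyl)-5-(TBSO)-7-[4-(TBSO)phenyl]hept-2-en-1-yl]-4-(TBSO)-2-hydroxy-6-methoxyphenyl}-3-phenylprop-2-en-1-one | COc1cc(O[Si](C)(C)C(C)(C)C)c([C@H](/C=C/C[C@H](O[Si](C)(C)C(C)(C)C)CCc2ccc(O[Si](C)(C)C(C)(C)C)cc2)c2ccc(OC(C)=O)cc2)c(O)c1C(=O)/C=C/c1ccccc1 | intermediate
31 | (E)-1-{3-[(1R,2E,5R)-5-(TBSO)-1,7-bis(4-hydroxyphenyl)hept-2-en-1-yl]-2,4-dihydroxy-6-methoxyphenyl}-3-phenylprop-2-en-1-one | COc1cc(O)c([C@H](/C=C/C[C@H](O[Si](C)(C)C(C)(C)C)CCc2ccc(O)cc2)c2ccc(O)cc2)c(O)c1C(=O)/C=C/c1ccccc1 | intermediate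
32 | (E)-1-{2,4-dihydroxy-3-[(1R,2E,5R)-5-hydroxy-1,7-bis(4-hydroxyphenyl)hept-2-en-1-yl]-6-methoxyphenyl}-3-phenylprop-2-en-1-one | COc1cc(O)c([C@H](/C=C/C[C@H](O)CCc2ccc(O)cc2)c2ccc(O)cc2)c(O)c1C(=O)/C=C/c1ccccc1 | target

## Step count and risks

Total step count: 23.
Longest linear sequence: 13 steps (steps 10–16, 18, 19, then 20–23; equally steps 1–9, then 20–23).

The three steps most likely to fail:

Step 20 (Mitsunobu etherification). A chelated, ortho-acylated phenol is a sluggish nucleophile, and the secondary cinnamyl-type alcohol can ionise, react SN2′ or eliminate to a diene, which would cost yield and stereochemical purity. The fallback sets out from enone 26 and comes back at ether 28. Enone 26 is reduced with the enantiomeric (S)-2-methyl-CBS-oxazaborolidine and BH3·SMe2 to the epimeric alcohol 4-[(1E,3R,5R)-3-hydroxy-5-(TBSO)-7-[4-(TBSO)phenyl]hept-1-en-1-yl]phenyl acetate F1. ClCO2Me and pyridine convert it into the allylic methyl carbonate 4-[(1E,3R,5R)-3-[(methoxycarbonyl)oxy]-5-(TBSO)-7-[4-(TBSO)phenyl]hept-1-en-1-yl]phenyl acetate F2. F2 is then coupled with phenol 14 under Pd(PPh3)4 catalysis (THF, 0 °C → rt). Ionisation and attack of the phenoxide on the allyl complex both occur with inversion, so the net result is retention, and attack at the alkyl-bearing terminus remote from the arene keeps the styrene conjugation and gives 28.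

Step 21 (aromatic Claisen rearrangement). The 2′-alkoxy and 2′-hydroxy chalcones may not tolerate 160 °C (flavanone closure, elimination of the secondary ether, ion-pair [1,3] shift with loss of chirality transfer). The fallback sets out from ketone 9 and comes back at compound 31, moving the sigmatropic step to the more robust acetophenone. Both MOM ethers of 9 are cleaved (HCl, MeOH) to give 1-(2,4-dihydroxy-6-methoxyphenyl)ethan-1-one F3. Its 4-OH is silylated (TBSCl, imidazole) to 1-[4-(TBSO)-2-hydroxy-6-methoxyphenyl]ethan-1-one F4. Mitsunobu reaction of F4 with alcohol 27 (PPh3, DIAD, toluene) gives the (3R)-configured aryl allyl ether F5. Heating in N,N-diethylaniline at 180 °C rearranges it to the C-alkylated acetophenone F6, with the same chirality transfer. Claisen–Schmidt condensation of F6 with benzaldehyde 10 (KOH, EtOH/H2O), which also cleaves the acetate and both aryl silyl ethers, delivers 31.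

Step 3 (ortho-formylation). The very electron-rich phenol 4 may over-react (bis-formylation, diarylmethane formation) or lose a MOM group. The fallback sets out from phenol 4 and comes back at aldehyde 6. Phenol 4 is converted with MOMCl and NaH into 1,3,5-tris(methoxymethoxy)benzene F7. Directed ortho-lithiation (n-BuLi, THF, 0 °C; all three ring positions are equivalent) and a DMF quench give 2,4,6-tris(methoxymethoxy)benzaldehyde F8. One of the two equivalent ortho MOM groups is then removed with carbonyl assistance (I2 cat., MeOH, rt); the hydrogen-bonded phenol that results slows the second cleavage, so the reaction stops at 6.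

## Further compounds

F1 | step 20 | 4-[(1E,3R,5R)-3-hydroxy-5-(TBSO)-7-[4-(TBSO)phenyl]hept-1-en-1-yl]phenyl acetate | CC(=O)Oc1ccc(/C=C/[C@H](O)C[C@H](O[Si](C)(C)C(C)(C)C)CCc2ccc(O[Si](C)(C)C(C)(C)C)cc2)cc1
F2 | step 20 | 4-[(1E,3R,5R)-3-[(methoxycarbonyl)oxy]-5-(TBSO)-7-[4-(TBSO)phenyl]hept-1-en-1-yl]phenyl acetate | CC(=O)Oc1ccc(/C=C/[C@H](OC(=O)OC)C[C@H](O[Si](C)(C)C(C)(C)C)CCc2ccc(O[Si](C)(C)C(C)(C)C)cc2)cc1
F3 | step 21 | 1-(2,4-dihydroxy-6-methoxyphenyl)ethan-1-one | COc1cc(O)cc(O)c1C(C)=O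
F4 | step 21 | 1-[4-(TBSO)-2-hydroxy-6-methoxyphenyl]ethan-1-one | COc1cc(O[Si](C)(C)C(C)(C)C)cc(O)c1C(C)=O
F5 | step 21 | 1-{2-{[(1E,3R,5R)-1-(4-acetoxyphenyl)-5-(TBSO)-7-[4-(TBSO)phenyl]hept-1-en-3-yl]oxy}-4-(TBSO)-6-methoxyphenyl}ethan-1-one | COc1cc(O[Si](C)(C)C(C)(C)C)cc(O[C@@H](/C=C/c2ccc(OC(C)=O)cc2)C[C@H](O[Si](C)(C)C(C)(C)C)CCc2ccc(O[Si](C)(C)C(C)(C)C)cc2)c1C(C)=O
F6 | step 21 | 1-{3-[(1R,2E,5R)-1-(4-acetoxyphenyl)-5-(TBSO)-7-[4-(TBSO)phenyl]hept-2-en-1-yl]-4-(TBSO)-2-hydroxy-6-methoxyphenyl}ethan-1-one | COc1cc(O[Si](C)(C)C(C)(C)C)c([C@H](/C=C/C[C@H](O[Si](C)(C)C(C)(C)C)CCc2ccc(O[Si](C)(C)C(C)(C)C)cc2)c2ccc(OC(C)=O)cc2)c(O)c1C(C)=O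
F7 | step 3 | 1,3,5-tris(methoxymethoxy)benzene | COCOc1cc(OCOC)cc(OCOC)c1
F8 | step 3 | 2,4,6-tris(methoxymethoxy)benzaldehyde | COCOc1cc(OCOC)c(C=O)c(OCOC)c1
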